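**Plan**

- Retrosynthesis: the C11–O aryl ether and the C3 ester are cut first and the C3 alcohol is taken back to a ketone. The bicyclic core is then opened at C2–C3 and C5–C10 in one stroke, and the resulting chain is cut at C6–C7 (enolate alkylation) and C9–C10 (SN2′ substitution).
- Forward: the chain C3–C4–C5–C6–C7–C8–C9–C10–C1–C2 is joined from methyl acrylate, a silyloxyacetaldehyde, but-2-yne and methyl 2,2-dimethylacetoacetate. One nickel-catalysed event then closes ring B (C5–C10) and ring A (C2–C3), in that order, in the same flask.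
- Enabling feature: in ring A, C3 and C5 are held 1,3 across the quaternary C4, and the three-carbon arm C10–C1–C2 matches them. Once C5–C10 has closed ring B, C10 is quaternary, so a metal on the arm can only move between C1 and C2, and C2 sits six atoms from the C3 carbonyl.
- Stereochemistry: C9 is set by copper–NHC-catalysed SN2′ substitution; C10 is relayed from C9 during ring B closure; C3 is relayed from C10 and the C4 methyls in a hydride reduction. The (E) arm comes from syn-hydroalumination and the (Z) triflate from a (Z)-enolate.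

Key step: step 10

Remark: atoms are numbered as in drimane (ring A: C1–C5 and C10; ring B: C5–C10; C11 is the oxygen-bearing CH2 on C9, C12 the methylidene carbon on C8, C15 the methyl on C10). The commercial availability of the chiral imidazolinium ligand precursor of step 3 is assumed.

Step 1
Reactants: 1 methyl acrylate; 2 {[tert-butyl(dimethyl)silyl]oxy}acetaldehyde
Product: 3 methyl 4-{[tert-butyl(dimethyl)silyl]oxy}-3-hydroxy-2-methylidenebutanoate (racemic)
Conditions: DABCO (0.5 equiv), neat, rt
Reagents that add atoms: none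
Why: Morita–Baylis–Hillman reaction, in which the amine-derived acrylate enolate adds to the unhindered aldehyde; the carbinol stereocentre is racemic and is erased in step 2.

Step 2
Reactants: 3 methyl 4-{[tert-butyl(dimethyl)silyl]oxy}-3-hydroxy-2-methylidenebutanoate
Product: 4 methyl (2Z)-2-(bromomethyl)-4-{[tert-butyl(dimethyl)silyl]oxy}but-2-enoate
Conditions: NBS, Me2S, CH2Cl2, 0 °C to rt
Reagents that add atoms: N-bromosuccinimide, O=C1CCC(=O)N1Br
Why: Corey–Kim-type activation of the allylic alcohol followed by SN2′ attack of bromide should give the conjugated, thermodynamically preferred (Z)-2-(bromomethyl)enoate with allylic transposition.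

Step 3
Reactants: 4 methyl (2Z)-2-(bromomethyl)-4-{[tert-butyl(dimethyl)silyl]oxy}but-2-enoate; 5 but-2-yne
Product: 7 methyl (3S,4E)-3-({[tert-butyl(dimethyl)silyl]oxy}methyl)-4-methyl-2-methylidenehex-4-enoate, via alkenylalane 6 (not isolated)
Conditions: 5, iBu2AlH, hexane, 55 °C; then 4, CuCl2·2H2O (2 mol %), chiral sulfonate-bearing imidazolinium salt (NHC precursor, 2.5 mol %), THF, −15 °C
Reagents that add atoms: none
Why: syn-hydroalumination fixes the (E)-butenyl geometry, and copper–NHC-catalysed enantioselective SN2′ allylic substitution (addition at the enoate β-carbon with loss of bromide) creates C9, the ligand enantiomer being chosen to give (3S).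

Step 4
Reactants: 7 methyl (3S,4E)-3-({[tert-butyl(dimethyl)silyl]oxy}methyl)-4-methyl-2-methylidenehex-4-enoate
Product: 8 (3S,4E)-3-({[tert-butyl(dimethyl)silyl]oxy}methyl)-4-methyl-2-methylidenehex-4-en-1-ol
Conditions: iBu2AlH (2.2 equiv), CH2Cl2, −78 °C
Reagents that add atoms: none
Why: 1,2-reduction of an α-methylene ester by iBu2AlH at low temperature should give the allylic alcohol without touching C9 or the silyl ether.

Step 5
Reactants: 8 (3S,4E)-3-({[tert-butyl(dimethyl)silyl]oxy}methyl)-4-methyl-2-methylidenehex-4-en-1-ol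
Product: 9 (3S,4E)-2-(bromomethyl)-3-({[tert-butyl(dimethyl)silyl]oxy}methyl)-4-methylhexa-1,4-diene
Conditions: CBr4, PPh3, CH2Cl2, 0 °C
Reagents that add atoms: tetrabromomethane, BrC(Br)(Br)Br
Why: Appel bromination under neutral conditions; SN2 and SN2′ displacement lead to the same 2-substituted allyl bromide, so regiochemistry is not an issue.

Step 6
Reactants: 9 (3S,4E)-2-(bromomethyl)-3-({[tert-butyl(dimethyl)silyl]oxy}methyl)-4-methylhexa-1,4-diene; 10 methyl 2,2-dimethyl-3-oxobutanoate
Product: 12 methyl (7R,8E)-7-({[tert-butyl(dimethyl)silyl]oxy}methyl)-2,2,8-trimethyl-6-methylidene-3-oxodec-8-enoate, via lithium enolate 11 (not isolated)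
Conditions: 10, LiN(iPr)2, THF, −78 °C; then 9, DMPU, −78 to −20 °C
Reagents that add atoms: none
Why: kinetic enolate alkylation forms C6–C7; the acetyl methyl is the only enolisable position of 10 because C4 is quaternary, and the allylic bromide is a good SN2 partner.

Step 7
Reactants: 12 methyl (7R,8E)-7-({[tert-butyl(dimethyl)silyl]oxy}methyl)-2,2,8-trimethyl-6-methylidene-3-oxodec-8-enoate
Product: 14 methyl (3Z,7R,8E)-7-({[tert-butyl(dimethyl)silyl]oxy}methyl)-2,2,8-trimethyl-6-methylidene-3-{[(trifluoromethyl)sulfonyl]oxy}deca-3,8-dienoate, via potassium Z-enolate 13 (not isolated)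
Conditions: KN(SiMe3)2, THF, −78 °C; then PhNTf2, −78 to 0 °C
Reagents that add atoms: N-phenylbis(trifluoromethanesulfonimide), O=S(=O)(N(c1ccccc1)S(=O)(=O)C(F)(F)F)C(F)(F)F
Why: enol triflate formation; the ketone can enolise only towards C6, and a ketone with a tertiary α′-carbon should give the (Z)-enolate, so that OTf ends up cis to C7 as the later ring closure requires.

Step 8
Reactants: 14 methyl (3Z,7R,8E)-7-({[tert-butyl(dimethyl)silyl]oxy}methyl)-2,2,8-trimethyl-6-methylidene-3-{[(trifluoromethyl)sulfonyl]oxy}deca-3,8-dienoate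
Product: 15 (3Z,7R,8E)-7-({[tert-butyl(dimethyl)silyl]oxy}methyl)-1-hydroxy-2,2,8-trimethyl-6-methylidenedeca-3,8-dien-3-yl trifluoromethanesulfonate
Conditions: iBu2AlH (2.5 equiv), CH2Cl2, −78 to −40 °C
Reagents that add atoms: none
Why: ester reduction to the neopentyl alcohol by iBu2AlH, to which alkenyl triflates and silyl ethers are inert at low temperature.

Step 9
Reactants: 15 (3Z,7R,8E)-7-({[tert-butyl(dimethyl)silyl]oxy}methyl)-1-hydroxy-2,2,8-trimethyl-6-methylidenedeca-3,8-dien-3-yl trifluoromethanesulfonate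
Product: 16 (3Z,7R,8E)-7-({[tert-butyl(dimethyl)silyl]oxy}methyl)-2,2,8-trimethyl-6-methylidene-1-oxodeca-3,8-dien-3-yl trifluoromethanesulfonate
Conditions: Dess–Martin periodinane, CH2Cl2, 0 °C to rt
Reagents that add atoms: none
Why: Dess–Martin oxidation of a primary alcohol; the aldehyde has a quaternary α-carbon and can neither enolise nor move into conjugation.

Step 10
Reactants: 16 (3Z,7R,8E)-7-({[tert-butyl(dimethyl)silyl]oxy}methyl)-2,2,8-trimethyl-6-methylidene-1-oxodeca-3,8-dien-3-yl trifluoromethanesulfonate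
Product: 17 (4aR,5R)-5-({[tert-butyl(dimethyl)silyl]oxy}methyl)-1,1,4a-trimethyl-6-methylidene-3,4,4a,5,6,7-hexahydronaphthalen-2(1H)-one
Conditions: Ni(cod)2 (10 mol %), PhP(CH2CH2PPh2)2 (12 mol %), 2,2,6,6-tetramethylpiperidine (1.5 equiv), toluene (0.01 M), 110 °C
Reagents that add atoms: none
Why: Proposed new method: zerovalent nickel inserts into the C5–OTf bond, the cationic alkenylnickel adds across C10=C1 in a 6-exo-trig carbometalation (C5–C10, ring B), the C1-alkylnickel, whose only β-hydrogens are on C2 because C10 is now quaternary, moves to C2 by β-hydride elimination and re-insertion, and the primary C2–Ni bond adds to the C3 aldehyde in a 6-exo-trig carbonyl insertion (C2–C3, ring A) before β-hydride elimination of the nickel alkoxide releases the C3 ketone and the base returns zerovalent nickel. The closest known reaction types are the nickel-catalysed Mizoroki–Heck cyclisation of alkenyl triflates, metal hydride chain walking as in redox-relay Heck reactions, and the nickel-catalysed carbonyl-Heck coupling of aryl triflates with aldehydes to ketones under this catalyst system; new is their union, with an alkylnickel instead of an arylnickel adding to the aldehyde. The only stereocentre formed, C10, is controlled by C9: the C10=C1 bond must lie coplanar with the C5–Ni bond, which puts C1 pseudo-equatorial and C15 pseudo-axial on the forming half-chair, and the C9 silyloxymethyl group should sit pseudo-axial, anti to C15, because an equatorial position would eclipse the C8 methylidene (A(1,3) strain) and be gauche to both substituents on C10; the (E) geometry of the arm leaves only a hydrogen syn to C9. The step needs 6-exo insertion into C10=C1 rather than 4-exo or 5-endo insertion into C8=C12, which ring size secures, and it needs the (Z) triflate so that C7 and C10 can be cis on C5=C6. It also needs the aldehyde to react with the C2- and not the C1-nickel isomer, which the higher stability and lower hindrance of the primary alkylnickel and the six-membered ring should secure, while the quaternary C4 blocks enolisation and any hydride path on that side. High dilution should suppress intermolecular carbonyl-Heck coupling.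

Step 11
Reactants: 17 (4aR,5R)-5-({[tert-butyl(dimethyl)silyl]oxy}methyl)-1,1,4a-trimethyl-6-methylidene-3,4,4a,5,6,7-hexahydronaphthalen-2(1H)-one
Product: 18 (2S,4aR,5R)-5-({[tert-butyl(dimethyl)silyl]oxy}methyl)-1,1,4a-trimethyl-6-methylidene-1,2,3,4,4a,5,6,7-octahydronaphthalen-2-ol
Conditions: NaBH4, MeOH/THF, 0 °C
Reagents that add atoms: none
Why: borohydride reduction in which hydride should attack C3 from the α face, away from the axial C15 methyl and the β-methyl on C4, to give the equatorial 3β (3S) alcohol, as with 4,4-dimethyl-3-oxo steroids and triterpenoids.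

Step 12
Reactants: 19 3-hydroxy-3-methylbutanoic acid
Product: 21 3-methyl-3-[(triethylsilyl)oxy]butanoic acid, via bis-silyl derivative 20 (not isolated)
Conditions: Et3SiOTf (2.2 equiv), 2,6-lutidine, CH2Cl2, 0 °C; then MeOH, K2CO3 (cat.), rt
Reagents that add atoms: triethylsilyl trifluoromethanesulfonate, CC[Si](CC)(CC)OS(=O)(=O)C(F)(F)F
Why: silylation of both the tertiary alcohol and the acid with the silyl triflate, followed by selective methanolysis of the much more labile silyl ester.

Step 13
Reactants: 18 (2S,4aR,5R)-5-({[tert-butyl(dimethyl)silyl]oxy}methyl)-1,1,4a-trimethyl-6-methylidene-1,2,3,4,4a,5,6,7-octahydronaphthalen-2-ol; 21 3-methyl-3-[(triethylsilyl)oxy]butanoic acid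
Product: 22 (2S,4aR,5R)-5-({[tert-butyl(dimethyl)silyl]oxy}methyl)-1,1,4a-trimethyl-6-methylidene-1,2,3,4,4a,5,6,7-octahydronaphthalen-2-yl 3-methyl-3-[(triethylsilyl)oxy]butanoate
Conditions: EDC·HCl, DMAP, CH2Cl2, rt
Reagents that add atoms: none
Why: Steglich esterification, which acylates hindered equatorial 3β-alcohols next to a gem-dimethyl carbon; the silyl ether keeps the tertiary hydroxyl of the acid out of the reaction.

Step 14
Reactants: 22 (2S,4aR,5R)-5-({[tert-butyl(dimethyl)silyl]oxy}methyl)-1,1,4a-trimethyl-6-methylidene-1,2,3,4,4a,5,6,7-octahydronaphthalen-2-yl 3-methyl-3-[(triethylsilyl)oxy]butanoate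
Product: 23 (2S,4aR,5R)-5-(hydroxymethyl)-1,1,4a-trimethyl-6-methylidene-1,2,3,4,4a,5,6,7-octahydronaphthalen-2-yl 3-hydroxy-3-methylbutanoate
Conditions: HF·pyridine, pyridine, THF, 0 °C to rt
Reagents that add atoms: none
Why: fluoride-mediated desilylation removes both silyl ethers in one operation under buffered conditions that should leave the ester and both alkenes untouched.

Step 15
Reactants: 23 (2S,4aR,5R)-5-(hydroxymethyl)-1,1,4a-trimethyl-6-methylidene-1,2,3,4,4a,5,6,7-octahydronaphthalen-2-yl 3-hydroxy-3-methylbutanoate; 24 7-hydroxy-2H-chromen-2-one (umbelliferone)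
Product: 25 (2S,4aR,5R)-1,1,4a-trimethyl-6-methylidene-5-{[(2-oxo-2H-chromen-7-yl)oxy]methyl}-1,2,3,4,4a,5,6,7-octahydronaphthalen-2-yl 3-hydroxy-3-methylbutanoate
Conditions: PPh3, DIAD, THF, 0 °C to rt
Reagents that add atoms: none
Why: Mitsunobu etherification, in which only the primary C11 alcohol is activated (the tertiary alcohol is inert) and the acidic phenol displaces it without touching C9.

**Compound list**

1 | methyl acrylate | C=CC(=O)OC | starting material
2 | {[tert-butyl(dimethyl)silyl]oxy}acetaldehyde | O=CCO[Si](C)(C)C(C)(C)C | starting material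
3 | methyl 4-{[tert-butyl(dimethyl)silyl]oxy}-3-hydroxy-2-methylidenebutanoate (racemic) | COC(=O)C(=C)C(O)CO[Si](C)(C)C(C)(C)C | intermediate
4 | methyl (2Z)-2-(bromomethyl)-4-{[tert-butyl(dimethyl)silyl]oxy}but-2-enoate | COC(=O)/C(CBr)=C/CO[Si](C)(C)C(C)(C)C | intermediate
5 | but-2-yne | CC#CC | starting material
6 | [(2E)-but-2-en-2-yl]bis(2-methylpropyl)alumane | C/C=C(\C)[Al](CC(C)C)CC(C)C | intermediate
7 | methyl (3S,4E)-3-({[tert-butyl(dimethyl)silyl]oxy}methyl)-4-methyl-2-methylidenehex-4-enoate | COC(=O)C(=C)[C@@H](CO[Si](C)(C)C(C)(C)C)/C(C)=C/C | intermediate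
8 | (3S,4E)-3-({[tert-butyl(dimethyl)silyl]oxy}methyl)-4-methyl-2-methylidenehex-4-en-1-ol | OCC(=C)[C@@H](CO[Si](C)(C)C(C)(C)C)/C(C)=C/C | intermediate
9 | (3S,4E)-2-(bromomethyl)-3-({[tert-butyl(dimethyl)silyl]oxy}methyl)-4-methylhexa-1,4-diene | BrCC(=C)[C@@H](CO[Si](C)(C)C(C)(C)C)/C(C)=C/C | intermediate
10 | methyl 2,2-dimethyl-3-oxobutanoate | COC(=O)C(C)(C)C(C)=O | starting material
11 | lithium 4-methoxy-3,3-dimethyl-4-oxobut-1-en-2-olate | COC(=O)C(C)(C)C(=C)O[Li] | intermediate
12 | methyl (7R,8E)-7-({[tert-butyl(dimethyl)silyl]oxy}methyl)-2,2,8-trimethyl-6-methylidene-3-oxodec-8-enoate | COC(=O)C(C)(C)C(=O)CCC(=C)[C@@H](CO[Si](C)(C)C(C)(C)C)/C(C)=C/C | intermediate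
13 | potassium (3Z,7R,8E)-7-({[tert-butyl(dimethyl)silyl]oxy}methyl)-1-methoxy-2,2,8-trimethyl-6-methylidene-1-oxodeca-3,8-dien-3-olate | COC(=O)C(C)(C)/C(O[K])=C/CC(=C)[C@@H](CO[Si](C)(C)C(C)(C)C)/C(C)=C/C | intermediate
14 | methyl (3Z,7R,8E)-7-({[tert-butyl(dimethyl)silyl]oxy}methyl)-2,2,8-trimethyl-6-methylidene-3-{[(trifluoromethyl)sulfonyl]oxy}deca-3,8-dienoate | COC(=O)C(C)(C)/C(OS(=O)(=O)C(F)(F)F)=C/CC(=C)[C@@H](CO[Si](C)(C)C(C)(C)C)/C(C)=C/C | intermediate
15 | (3Z,7R,8E)-7-({[tert-butyl(dimethyl)silyl]oxy}methyl)-1-hydroxy-2,2,8-trimethyl-6-methylidenedeca-3,8-dien-3-yl trifluoromethanesulfonate | OCC(C)(C)/C(OS(=O)(=O)C(F)(F)F)=C/CC(=C)[C@@H](CO[Si](C)(C)C(C)(C)C)/C(C)=C/C | intermediate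
16 | (3Z,7R,8E)-7-({[tert-butyl(dimethyl)silyl]oxy}methyl)-2,2,8-trimethyl-6-methylidene-1-oxodeca-3,8-dien-3-yl trifluoromethanesulfonate | O=CC(C)(C)/C(OS(=O)(=O)C(F)(F)F)=C/CC(=C)[C@@H](CO[Si](C)(C)C(C)(C)C)/C(C)=C/C | intermediate
17 | (4aR,5R)-5-({[tert-butyl(dimethyl)silyl]oxy}methyl)-1,1,4a-trimethyl-6-methylidene-3,4,4a,5,6,7-hexahydronaphthalen-2(1H)-one | C=C1CC=C2C(C)(C)C(=O)CC[C@]2(C)[C@@H]1CO[Si](C)(C)C(C)(C)C | intermediate
18 | (2S,4aR,5R)-5-({[tert-butyl(dimethyl)silyl]oxy}methyl)-1,1,4a-trimethyl-6-methylidene-1,2,3,4,4a,5,6,7-octahydronaphthalen-2-ol | C=C1CC=C2C(C)(C)[C@@H](O)CC[C@]2(C)[C@@H]1CO[Si](C)(C)C(C)(C)C | intermediate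
19 | 3-hydroxy-3-methylbutanoic acid | CC(C)(O)CC(=O)O | starting material
20 | triethylsilyl 3-methyl-3-[(triethylsilyl)oxy]butanoate | CC[Si](CC)(CC)OC(=O)CC(C)(C)O[Si](CC)(CC)CC | intermediate
21 | 3-methyl-3-[(triethylsilyl)oxy]butanoic acid | CC[Si](CC)(CC)OC(C)(C)CC(=O)O | intermediate
22 | (2S,4aR,5R)-5-({[tert-butyl(dimethyl)silyl]oxy}methyl)-1,1,4a-trimethyl-6-methylidene-1,2,3,4,4a,5,6,7-octahydronaphthalen-2-yl 3-methyl-3-[(triethylsilyl)oxy]butanoate | C=C1CC=C2C(C)(C)[C@@H](OC(=O)CC(C)(C)O[Si](CC)(CC)CC)CC[C@]2(C)[C@@H]1CO[Si](C)(C)C(C)(C)C | intermediate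
23 | (2S,4aR,5R)-5-(hydroxymethyl)-1,1,4a-trimethyl-6-methylidene-1,2,3,4,4a,5,6,7-octahydronaphthalen-2-yl 3-hydroxy-3-methylbutanoate | C=C1CC=C2C(C)(C)[C@@H](OC(=O)CC(C)(C)O)CC[C@]2(C)[C@@H]1CO | intermediate
24 | 7-hydroxy-2H-chromen-2-one (umbelliferone) | Oc1ccc2ccc(=O)oc2c1 | starting material
25 | (2S,4aR,5R)-1,1,4a-trimethyl-6-methylidene-5-{[(2-oxo-2H-chromen-7-yl)oxy]methyl}-1,2,3,4,4a,5,6,7-octahydronaphthalen-2-yl 3-hydroxy-3-methylbutanoate | C=C1CC=C2C(C)(C)[C@@H](OC(=O)CC(C)(C)O)CC[C@]2(C)[C@@H]1COc1ccc2ccc(=O)oc2c1 | target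

**Step count and risks**

Total step count: 15. Longest linear sequence: 14 steps (steps 1–11 and 13–15; step 12 is a side branch).

Steps most likely to fail:

1. Step 10. The alkylnickel may be lost by β-hydride elimination and dissociation before it adds to the aldehyde. Carbonyl insertion may occur from the C1-nickel isomer and close a five-membered ring. Nickel hydride may move the C8 methylidene into the ring. Facial selectivity at C10 may be poor. The fallback sets out from 16 and returns at 17. A conventional cationic Mizoroki–Heck cyclisation (Pd(OAc)2, BINAP in its matched enantiomer, 1,2,2,6,6-pentamethylpiperidine, toluene, 80 °C) should stop after β-hydride elimination at the ring B diene aldehyde 2-[(5R,6R)-5-({[tert-butyl(dimethyl)silyl]oxy}methyl)-6-ethenyl-6-methyl-4-methylidenecyclohex-1-en-1-yl]-2-methylpropanal F1, with ligand and C9 together controlling C10. Ring A would then be closed by chelation-assisted intramolecular hydroacylation of the vinyl group (RhCl(PPh3)3, 2-amino-3-picoline, benzoic acid, toluene, 130 °C, then dilute aqueous acid), which forms C2–C3 and gives 17.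

2. Step 3. Enantioselectivity may be low, an isobutyl group may transfer in place of the butenyl group, or a second conjugate addition to the product acrylate may compete. The fallback sets out from 2 and returns at 8, and sets C9 by 1,3-chirality transfer instead of catalysis.
   - Wittig olefination of 2 with 3-(triphenyl-λ5-phosphanylidene)butan-2-one should give (3E)-5-{[tert-butyl(dimethyl)silyl]oxy}-3-methylpent-3-en-2-one F2.
   - Corey–Bakshi–Shibata reduction ((S)-2-methyl-CBS-oxazaborolidine, BH3·SMe2) should give (2R,3E)-5-{[tert-butyl(dimethyl)silyl]oxy}-3-methylpent-3-en-2-ol F3.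
   - Johnson–Claisen rearrangement (triethyl orthoacetate, catalytic propionic acid, 140 °C) through a chair with the methyl group equatorial should give ethyl (3R,4E)-3-({[tert-butyl(dimethyl)silyl]oxy}methyl)-4-methylhex-4-enoate F4.
   - Half-reduction (iBu2AlH, 1 equiv, −78 °C) should give (3R,4E)-3-({[tert-butyl(dimethyl)silyl]oxy}methyl)-4-methylhex-4-enal F5.
   - Amine-catalysed α-methylenation (aqueous formaldehyde, pyrrolidine, propionic acid) should give (3S,4E)-3-({[tert-butyl(dimethyl)silyl]oxy}methyl)-4-methyl-2-methylidenehex-4-enal F6.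
   - Luche reduction (NaBH4, CeCl3·7H2O, MeOH) then gives 8.

3. Step 15. Displacement at the β-branched C11 carbinol may be slow, so that the activated alcohol is diverted to elimination or hydrazide by-products. The fallback sets out from 23 and 24 and returns at 25, and forms the aryl–oxygen bond instead of the alkyl–oxygen bond. Compound 24 is converted (Tf2O, pyridine, CH2Cl2) into 2-oxo-2H-chromen-7-yl trifluoromethanesulfonate F7. Palladium-catalysed C–O cross-coupling of the primary alcohol of 23 with F7 ([Pd(C3H5)Cl]2, RockPhos, K3PO4, toluene, 90 °C) should then give 25, the tertiary alcohol being too hindered to couple.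

**Further compounds**

F1 | step 10 | 2-[(5R,6R)-5-({[tert-butyl(dimethyl)silyl]oxy}methyl)-6-ethenyl-6-methyl-4-methylidenecyclohex-1-en-1-yl]-2-methylpropanal | O=CC(C)(C)C1=CCC(=C)[C@@H](CO[Si](C)(C)C(C)(C)C)[C@@]1(C)C=C
F2 | step 3 | (3E)-5-{[tert-butyl(dimethyl)silyl]oxy}-3-methylpent-3-en-2-one | CC(=O)/C(C)=C/CO[Si](C)(C)C(C)(C)C
F3 | step 3 | (2R,3E)-5-{[tert-butyl(dimethyl)silyl]oxy}-3-methylpent-3-en-2-ol | C[C@@H](O)/C(C)=C/CO[Si](C)(C)C(C)(C)C
F4 | step 3 | ethyl (3R,4E)-3-({[tert-butyl(dimethyl)silyl]oxy}methyl)-4-methylhex-4-enoate | CCOC(=O)C[C@@H](CO[Si](C)(C)C(C)(C)C)/C(C)=C/C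
F5 | step 3 | (3R,4E)-3-({[tert-butyl(dimethyl)silyl]oxy}methyl)-4-methylhex-4-enal | O=CC[C@@H](CO[Si](C)(C)C(C)(C)C)/C(C)=C/C
F6 | step 3 | (3S,4E)-3-({[tert-butyl(dimethyl)silyl]oxy}methyl)-4-methyl-2-methylidenehex-4-enal | O=CC(=C)[C@@H](CO[Si](C)(C)C(C)(C)C)/C(C)=C/C
F7 | step 15 | 2-oxo-2H-chromen-7-yl trifluoromethanesulfonate | O=c1ccc2ccc(OS(=O)(=O)C(F)(F)F)cc2o1
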